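Late in Monday's run the readings of Q fall nearly first order, at a mean 0.154 /d between 4.00 d and 15.0 d. Wednesday's Q falls nearly in a straight line after its peak, by 0.0406 /d of the charge between 2.08 d and 4.00 d. A straight fall suggests that a fixed amount of Q decays while the rest is held back.

| flask | Z | remark | time |
|---|---|---|---|
| Monday's | 0.30 M | run made earlier |  |
| Wednesday's | 0.45 M | run made earlier |  |
| flask | 0.60 M |  | 12 d |

- Monday's (time / d: Q / %): 0.250: 28.5; 0.500: 39.8; 1.04: 42.5; 2.08: 36.6; 4.00: 27.2; 8.00: 15.4; 15.0: 5.0
- Wednesday's (time / d: Q / %): 0.250: 29.1; 0.500: 40.3; 1.04: 43.6; 2.08: 39.6; 4.00: 31.8; 8.00: 17.4; 15.0: 6.2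

(standard deviation of a reading: 0.3 percentage points)

- time, not beyond 12 d, at which the flask holds most Q
- the amount of Q, in percent of the Z charged, at that time

- what was read earlier has a scatter of 0.3 percentage points, one standard deviation
- a reading or a percentage of Q counts all its forms, free or not

Dividing the straight fall by the first-order constant removes time. What remains is the ceiling share, the fraction of the charge taken to stand free, as under a solubility limit:

ceiling share, Wednesday's run = 0.0406 /d / 0.154 /d = 0.264

The same ceiling in a larger charge is a smaller fraction: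

ceiling share, flask = 0.264 × 0.45 M / 0.60 M = 0.198

fall, flask = 0.154 /d × 0.198 = 0.0305 /d of the charge

The flask's reckoned fall is slower than Wednesday's read one, but it is still a loss of Q after the peak. The decision is therefore to stop the flask early, near 1.04 d, and to expect about Wednesday's 43.6%.

The forecast stands higher and later than this reckoning, at 44.2% and 1.05 d, on the ground that “only free Q decays and free Q is capped”.

The flask peaks at 1.00 d with 43.6%.

    Z → G (k = 3.70 × 10⁻⁴ /s)
    G ⇌ Q (K = 6.70, k = 2.60 × 10⁻⁵ /s)
    G ⇌ J (K = 50.0, k = 3.60 × 10⁻⁷ /s)
    E ⇌ Q, rate k4*(cs4 - [Q]) while solid is left; crystals form when [Q] > cs4 (solubility = 0.110 M, k = 0.00160 /s)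
    2 Z → X (k = 5.10 × 10⁻⁵ /M/s)
    G → L (k = 2.40 × 10⁻⁵ /s)

At that peak, 25.2% of the charge stands as crystals E, counted in Q. A neighbour flask is charged with 2.4 M. Its ceiling share is 0.0495, so its Q should fall by 0.00762 /d of the charge, a rate worth 9.14% of the charge in 12 d. Its best is 38.3%. At 12.0 d it holds 30.5%, which is 7.8 percentage points below its best, with E still at 25.9%.

The runs stem from a simulated flask for substances that don't exist.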